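**Retrosynthetic overview**

- The target is traced back, by Horner–Wadsworth–Emmons olefination, ester reduction and acetylation, to a C13 methyl ketone, and this by conjugate hydrogenation to a bicyclic 8,11-dien-13-one 19-acid.
- Key disconnection: the C9–C10 bond of ring B. The precursor is a monocyclic lactone in which the C19 carboxyl is tied to C10 (temporary ring C4–C19(=O)–O–C10–C5) and the side chain is a pseudoionone-type dienone (C8=C9–C11=C12–C13=O).
- Enabling feature: the C19 carboxyl on C4 and the methyl-bearing C10 are 1,3-related across C5 on ring A and cis in the target. C10 can therefore be stored as a tertiary γ-lactone that ionizes to the C10 cation and returns the acid, while C9 sits at six-ring distance through C5–C6–C7–C8.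
- The lactone comes from a keto-lactone (vinyl addition, oxidative transposition, Wittig), and this from an arene by asymmetric Birch reductive methylation (C4), hydrogenation and protolactonization (C5, auxiliary release).
- Order of ring formation: ring A (from the benzene ring), then the temporary lactone ring, then ring B last.

Key step: step 9

Numbering: labdane numbering of the target (C4, C5, C10, C19 carboxyl, C20 methyl on C10) is used for all intermediates.

Assumption: the potassium enolate of the (S)-2-(methoxymethyl)pyrrolidine benzamide is taken to be methylated on the face that gives the (S) quaternary centre; if this 2,3-dialkyl substrate shows the opposite sense, the (R)-auxiliary is used and nothing else changes.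

**Step 1**
Reactants: 1 2-bromo-3-methylbenzoic acid; 2 (S)-2-(methoxymethyl)pyrrolidine
Product: 4 [(2S)-2-(methoxymethyl)pyrrolidin-1-yl](2-bromo-3-methylphenyl)methanone, via acid chloride 3 (not isolated)
Conditions: (COCl)2, cat. DMF, CH2Cl2, 0 °C to rt; then 2, Et3N, CH2Cl2, 0 °C to rt
Reagents that add atoms: none
Why: Acid chloride formation followed by N-acylation of the secondary amine (amide coupling) should leave the aryl bromide untouched, and the only stereocentre is that of the auxiliary.

**Step 2**
Reactants: 4 [(2S)-2-(methoxymethyl)pyrrolidin-1-yl](2-bromo-3-methylphenyl)methanone; 5 2-methyl-2-vinyl-1,3-dioxolane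
Product: 7 [(2S)-2-(methoxymethyl)pyrrolidin-1-yl]{3-methyl-2-[2-(2-methyl-1,3-dioxolan-2-yl)ethyl]phenyl}methanone, via alkylborane 6 (not isolated)
Conditions: 5, 9-BBN-H, THF, 0 °C to rt; then 4, Pd(OAc)2 (5 mol %), SPhos, K3PO4, THF/H2O, 65 °C
Reagents that add atoms: none
Why: Anti-Markovnikov hydroboration of the vinyl ketal and B-alkyl Suzuki–Miyaura coupling with the di-ortho-substituted aryl bromide (hence the bulky biarylphosphine) should install C6, C7, C8 and C17 with the ketone masked; no stereocentre is formed.

**Step 3**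
Reactants: 7 [(2S)-2-(methoxymethyl)pyrrolidin-1-yl]{3-methyl-2-[2-(2-methyl-1,3-dioxolan-2-yl)ethyl]phenyl}methanone
Product: 9 [(1S)-1,3-dimethyl-2-[2-(2-methyl-1,3-dioxolan-2-yl)ethyl]cyclohexa-2,5-dien-1-yl][(2S)-2-(methoxymethyl)pyrrolidin-1-yl]methanone, via potassium enolate 8 (not isolated)
Conditions: K (2.2 equiv), NH3(l)/THF, t-BuOH (1 equiv), −78 °C; then MeI, −78 °C
Reagents that add atoms: iodomethane, CI
Why: Birch reductive alkylation: the electron-poor benzamide ring is reduced to the amide enolate, which is C-methylated in situ to the 1,4-diene, and the new quaternary centre C4 is set by the pyrrolidine auxiliary, whose methoxymethyl arm binds potassium and shields one enolate face.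

**Step 4**
Reactants: 9 [(1S)-1,3-dimethyl-2-[2-(2-methyl-1,3-dioxolan-2-yl)ethyl]cyclohexa-2,5-dien-1-yl][(2S)-2-(methoxymethyl)pyrrolidin-1-yl]methanone
Product: 10 [(1S)-1,3-dimethyl-2-[2-(2-methyl-1,3-dioxolan-2-yl)ethyl]cyclohex-2-en-1-yl][(2S)-2-(methoxymethyl)pyrrolidin-1-yl]methanone
Conditions: H2 (3 atm), RhCl(PPh3)3 (5 mol %), benzene/EtOH, rt
Reagents that add atoms: none
Why: Homogeneous hydrogenation with RhCl(PPh3)3 should reduce only the cis-disubstituted C2=C3 alkene and leave the tetrasubstituted C5=C10 alkene, which is inert to this catalyst; no stereocentre is formed.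

**Step 5**
Reactants: 10 [(1S)-1,3-dimethyl-2-[2-(2-methyl-1,3-dioxolan-2-yl)ethyl]cyclohex-2-en-1-yl][(2S)-2-(methoxymethyl)pyrrolidin-1-yl]methanone
Product: 12 (1S,5R,8S)-1,5-dimethyl-8-(3-oxobutyl)-6-oxabicyclo[3.2.1]octan-7-one, via iminium ether 11 (not isolated)
Conditions: CF3CO2H/H2O (9:1), CH2Cl2, 0 °C to rt
Reagents that add atoms: water, O
Why: Acid-mediated lactonization of the β,γ-unsaturated tertiary amide (the proton analogue of amide halolactonization) should protonate C5, trap the tertiary C10 cation with the amide oxygen on the face of C19 and release the auxiliary and the ketone on hydrolysis, with C5 set by anti addition (H trans to the lactone bridge), which is also the more stable epimer with the chain equatorial on ring A.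

**Step 6**
Reactants: 12 (1S,5R,8S)-1,5-dimethyl-8-(3-oxobutyl)-6-oxabicyclo[3.2.1]octan-7-one
Product: 13 (1S,5R,8S)-8-(3-hydroxy-3-methylpent-4-en-1-yl)-1,5-dimethyl-6-oxabicyclo[3.2.1]octan-7-one (both carbinol epimers)
Conditions: CH2=CHMgBr (1.2 equiv), THF, −78 °C; aq. NH4Cl
Reagents that add atoms: vinylmagnesium bromide, C=C[Mg]Br
Why: Grignard 1,2-addition at low temperature should be chemoselective for the methyl ketone over the hindered bridged lactone with its quaternary α-carbon, and the new carbinol centre forms as a mixture that is erased in step 7.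

**Step 7**
Reactants: 13 (1S,5R,8S)-8-(3-hydroxy-3-methylpent-4-en-1-yl)-1,5-dimethyl-6-oxabicyclo[3.2.1]octan-7-one
Product: 14 (1S,5R,8S)-1,5-dimethyl-8-(3-methyl-5-oxopent-3-en-1-yl)-6-oxabicyclo[3.2.1]octan-7-one (E/Z mixture at C8=C9)
Conditions: pyridinium chlorochromate (C5H5NH)[CrO3Cl] (3 equiv), 4 Å molecular sieves, CH2Cl2, rt
Reagents that add atoms: pyridinium chlorochromate, [O-][Cr](=O)(=O)Cl.c1cc[nH+]cc1
Why: Babler–Dauben oxidative transposition: the chromate ester of the tertiary allylic alcohol should undergo a [3,3] shift and the primary allylic chromate is oxidized to the enal, the C8=C9 geometry being immaterial because C9 becomes part of the ring alkene in step 9.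

**Step 8**
Reactants: 14 (1S,5R,8S)-1,5-dimethyl-8-(3-methyl-5-oxopent-3-en-1-yl)-6-oxabicyclo[3.2.1]octan-7-one
Product: 15 (1S,5R,8S)-1,5-dimethyl-8-[(5E)-3-methyl-7-oxoocta-3,5-dien-1-yl]-6-oxabicyclo[3.2.1]octan-7-one (E/Z mixture at C8=C9)
Conditions: Ph3P=CHC(O)CH3, toluene, 80 °C
Reagents that add atoms: 1-(triphenylphosphoranylidene)propan-2-one, CC(=O)C=P(c1ccccc1)(c1ccccc1)c1ccccc1
Why: Wittig olefination of the enal with the stabilized acetonyl ylide should give the E C11=C12 alkene and complete the pseudoionone-type dienone under neutral conditions that spare the lactone.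

**Step 9**
Reactants: 15 (1S,5R,8S)-1,5-dimethyl-8-[(5E)-3-methyl-7-oxoocta-3,5-dien-1-yl]-6-oxabicyclo[3.2.1]octan-7-one
Product: 16 (4S,5R,10S,11E)-13-oxo-14,15-dinorlabda-8,11-dien-19-oic acid
Conditions: conc. H2SO4 (5 equiv), CH2Cl2, −10 to 0 °C, two-phase; poured onto ice
Reagents that add atoms: none
Why: Proposed new method: sulfuric acid should protonate the lactone and cleave its tertiary alkyl–oxygen bond (C10–O), so that the C10 cation, with the departing C19 carboxyl still covering its β face, is captured on the α lobe by C9 of the dienone chain, and loss of H9 from the C8 cation restores the conjugated 8,11-dien-13-one while the leaving group stays in the molecule as the C19 acid (a net isomerization). The closest known reaction types are the sulfuric acid cyclization of pseudoionone to β-ionone (a tertiary cation attacks the inner carbon of the γ,δ-alkene of a dienone, then a proton is lost into conjugation) and the acid-promoted Friedel–Crafts cycloalkylation of tertiary γ-lactones onto a tethered arene; a tertiary lactone as initiator of a cation–olefin closure is the new element. Ring B closes in the 6-endo-trig mode (C8 and C9 both end up in the ring) through a chair-like transition state. The only new stereocentre, C10, is controlled by C5: with the C6 chain equatorial on ring A the ring-B chair forces a trans fusion, which places the C10 methyl axial and cis to the axial C19 carboxyl. The selectivities needed are bonding at C9 and not C8 (bonding at C8 would leave a cation conjugated to the carbonyl), the tetrasubstituted position of the ring alkene (thermodynamic, conjugation with the enone as in β-ionone) and trans over cis fusion (chair transition state, β face blocked by the carboxyl). Because lactone, C10 cation and the ring-A alkenes interconvert in the acid, both C8=C9 geometries of 15 and any C5 epimer should be funnelled into the one product.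

**Step 10**
Reactants: 16 (4S,5R,10S,11E)-13-oxo-14,15-dinorlabda-8,11-dien-19-oic acid
Product: 17 (4S,5R,10S)-13-oxo-14,15-dinorlabd-8-en-19-oic acid
Conditions: H2 (1 atm, 1 equiv uptake), Pd/C (5 %), EtOAc, rt
Reagents that add atoms: none
Why: Catalytic hydrogenation of the β-ionone type should saturate the accessible, carbonyl-conjugated disubstituted C11=C12 alkene and leave the hindered tetrasubstituted C8=C9 alkene; no stereocentre is formed.

**Step 11**
Reactants: 17 (4S,5R,10S)-13-oxo-14,15-dinorlabd-8-en-19-oic acid
Product: 18 (4S,5R,10S,13E)-15-ethoxy-15-oxolabda-8,13-dien-19-oic acid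
Conditions: (EtO)2P(O)CH2CO2Et (2.2 equiv), NaH (3.3 equiv), THF, 0 °C to reflux; chromatographic removal of the minor 13Z isomer
Reagents that add atoms: triethyl phosphonoacetate, CCOC(=O)CP(=O)(OCC)OCC
Why: Horner–Wadsworth–Emmons olefination of the methyl ketone, with the C19 acid carried as its sodium carboxylate, should give mainly the E trisubstituted enoate, and the minor Z isomer is separated at this stage.

**Step 12**
Reactants: 18 (4S,5R,10S,13E)-15-ethoxy-15-oxolabda-8,13-dien-19-oic acid
Product: 19 (4S,5R,10S,13E)-15-hydroxylabda-8,13-dien-19-oic acid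
Conditions: i-Bu2AlH (5 equiv), THF/toluene, −78 to −20 °C; cold dil. aq. HCl
Reagents that add atoms: none
Why: Aluminium hydride 1,2-reduction of the conjugated ethyl ester should give the allylic alcohol, while the neopentyl, axial C19 carboxylate (present as its aluminium salt) should resist reduction at low temperature and the E geometry is untouched.

**Step 13**
Reactants: 19 (4S,5R,10S,13E)-15-hydroxylabda-8,13-dien-19-oic acid
Product: 20 (4S,5R,10S,13E)-15-acetoxylabda-8,13-dien-19-oic acid
Conditions: Ac2O, pyridine, cat. DMAP, CH2Cl2, 0 °C to rt; aq. NaHCO3, then dil. HCl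
Reagents that add atoms: acetic anhydride, CC(=O)OC(C)=O
Why: Pyridine/DMAP-promoted O-acetylation of the primary allylic alcohol should be clean, and any mixed anhydride at the hindered C19 acid is hydrolysed back to the acid on aqueous work-up.

**Compound list**

1 | 2-bromo-3-methylbenzoic acid | Cc1cccc(C(=O)O)c1Br | starting material
2 | (S)-2-(methoxymethyl)pyrrolidine | COC[C@@H]1CCCN1 | starting material
3 | 2-bromo-3-methylbenzoyl chloride | Cc1cccc(C(=O)Cl)c1Br | intermediate
4 | [(2S)-2-(methoxymethyl)pyrrolidin-1-yl](2-bromo-3-methylphenyl)methanone | Cc1cccc(C(=O)N2CCC[C@H]2COC)c1Br | intermediate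
5 | 2-methyl-2-vinyl-1,3-dioxolane | C=CC1(C)OCCO1 | starting material
6 | 9-[2-(2-methyl-1,3-dioxolan-2-yl)ethyl]-9-borabicyclo[3.3.1]nonane | CC1(CCB2C3CCCC2CCC3)OCCO1 | intermediate
7 | [(2S)-2-(methoxymethyl)pyrrolidin-1-yl]{3-methyl-2-[2-(2-methyl-1,3-dioxolan-2-yl)ethyl]phenyl}methanone | Cc1cccc(C(=O)N2CCC[C@H]2COC)c1CCC1(C)OCCO1 | intermediate
8 | potassium amide enolate of the 1,4-dihydro derivative of 7 | [K+].[O-]C(N1CCC[C@H]1COC)=C1C=CCC(C)=C1CCC1(C)OCCO1 | intermediate
9 | [(1S)-1,3-dimethyl-2-[2-(2-methyl-1,3-dioxolan-2-yl)ethyl]cyclohexa-2,5-dien-1-yl][(2S)-2-(methoxymethyl)pyrrolidin-1-yl]methanone | C[C@]1(C(=O)N2CCC[C@H]2COC)C=CCC(C)=C1CCC1(C)OCCO1 | intermediate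
10 | [(1S)-1,3-dimethyl-2-[2-(2-methyl-1,3-dioxolan-2-yl)ethyl]cyclohex-2-en-1-yl][(2S)-2-(methoxymethyl)pyrrolidin-1-yl]methanone | C[C@]1(C(=O)N2CCC[C@H]2COC)CCCC(C)=C1CCC1(C)OCCO1 | intermediate
11 | iminium ether (O-alkyl imidate salt) of the lactone, trifluoroacetate | C[C@@]12CCC[C@@](C)(OC1=[N+]1CCC[C@H]1COC)[C@H]2CCC(C)=O.[O-]C(=O)C(F)(F)F | intermediate
12 | (1S,5R,8S)-1,5-dimethyl-8-(3-oxobutyl)-6-oxabicyclo[3.2.1]octan-7-one | C[C@@]12CCC[C@@](C)(OC1=O)[C@H]2CCC(C)=O | intermediate
13 | (1S,5R,8S)-8-(3-hydroxy-3-methylpent-4-en-1-yl)-1,5-dimethyl-6-oxabicyclo[3.2.1]octan-7-one, carbinol epimers | C[C@@]12CCC[C@@](C)(OC1=O)[C@H]2CCC(C)(O)C=C | intermediate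
14 | (1S,5R,8S)-1,5-dimethyl-8-(3-methyl-5-oxopent-3-en-1-yl)-6-oxabicyclo[3.2.1]octan-7-one, E/Z at C8=C9 | C[C@@]12CCC[C@@](C)(OC1=O)[C@H]2CCC(C)=CC=O | intermediate
15 | (1S,5R,8S)-1,5-dimethyl-8-[(5E)-3-methyl-7-oxoocta-3,5-dien-1-yl]-6-oxabicyclo[3.2.1]octan-7-one, E/Z at C8=C9 | C[C@@]12CCC[C@@](C)(OC1=O)[C@H]2CCC(C)=C/C=C/C(C)=O | intermediate
16 | (4S,5R,10S,11E)-13-oxo-14,15-dinorlabda-8,11-dien-19-oic acid | CC(=O)/C=C/C1=C(C)CC[C@H]2[C@@](C)(C(=O)O)CCC[C@]12C | intermediate
17 | (4S,5R,10S)-13-oxo-14,15-dinorlabd-8-en-19-oic acid | CC(=O)CCC1=C(C)CC[C@H]2[C@@](C)(C(=O)O)CCC[C@]12C | intermediate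
18 | (4S,5R,10S,13E)-15-ethoxy-15-oxolabda-8,13-dien-19-oic acid | CCOC(=O)/C=C(\C)CCC1=C(C)CC[C@H]2[C@@](C)(C(=O)O)CCC[C@]12C | intermediate
19 | (4S,5R,10S,13E)-15-hydroxylabda-8,13-dien-19-oic acid | OC/C=C(\C)CCC1=C(C)CC[C@H]2[C@@](C)(C(=O)O)CCC[C@]12C | intermediate
20 | (4S,5R,10S,13E)-15-acetoxylabda-8,13-dien-19-oic acid | CC(=O)OC/C=C(\C)CCC1=C(C)CC[C@H]2[C@@](C)(C(=O)O)CCC[C@]12C | target

**Step count and risks**

Total step count: 13. Longest linear sequence: 13 steps (1 to 20).

Step 9 (Proposed new method). The ion pair may return to the lactone faster than C9 captures it. The strong acid may also cause decarbonylation of the tertiary acid, a hydride shift from C5 to C10, cis ring fusion or incomplete migration of the ring alkene into conjugation. The fallback uses known chemistry, sets out from 15 and comes back at 17. The tertiary alkyl–oxygen bond of 15 is cleaved by E1 elimination under the conditions that cleave tert-butyl esters (Me3SiOTf, 2,6-lutidine, CH2Cl2; aqueous acid work-up) to give the ene acid (1S)-1,3-dimethyl-2-[(5E)-3-methyl-7-oxoocta-3,5-dien-1-yl]cyclohex-2-ene-1-carboxylic acid F1; its ring-alkene isomers are equivalent for what follows. Me3SiCHN2 in toluene/MeOH gives the methyl ester F2. Ring B is then closed by the classical proton-initiated closure of the pseudoionone type, the cation now coming from protonation of the ring alkene under milder acid (MeSO3H, CH2Cl2, 0 °C), to give methyl (4S,5R,10S,11E)-13-oxo-14,15-dinorlabda-8,11-dien-19-oate F3. Hydrogenation as in step 10 gives the keto ester F4, and SN2 demethylation of the hindered ester (LiSPr, HMPA, rt) returns acid 17.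

Step 3. The facial selectivity of the methylation of enolate 8 may be insufficient or reversed for this 2,3-dialkyl substrate, and over-reduction may compete. The fallback sets out from 7 and comes back at 9, with reduction and alkylation separated. Birch reduction with protonation (K, NH3, t-BuOH, −78 °C; NH4Cl) gives the 1,4-dihydrobenzamide F5. Its lithium enolate (LiN(i-Pr)2, THF, −78 °C) is then methylated with MeI. This enolate is formed under aprotic lithium conditions and is expected to show the complementary facial bias, so one of the two protocols, with the matching auxiliary enantiomer, should give 9. The C4 epimers are diastereomers and can also be separated at this stage.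

Step 11. The E selectivity of the olefination of the methyl ketone may be incomplete and the 13Z isomer hard to remove. The fallback sets out from 17 and comes back at 19, so that 18 is bypassed. The methyl ketone is converted through its kinetic enol phosphate (LiN(i-Pr)2; ClP(O)(OEt)2; LiN(i-Pr)2, THF, −78 °C to rt) into the terminal alkyne (4S,5R,10S)-15,16-dinorlabd-8-en-13-yn-19-oic acid F6. Zirconium-catalysed methylalumination (Me3Al, Cp2ZrCl2, CH2Cl2), followed by trapping of the alkenylalane as its ate complex with formaldehyde (n-BuLi; (CH2O)n, THF), then gives allylic alcohol 19 with the 13E geometry fixed by syn addition.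

**Further compounds**

F1 | step 9 | (1S)-1,3-dimethyl-2-[(5E)-3-methyl-7-oxoocta-3,5-dien-1-yl]cyclohex-2-ene-1-carboxylic acid | C[C@]1(C(=O)O)CCCC(C)=C1CCC(C)=C/C=C/C(C)=O
F2 | step 9 | methyl (1S)-1,3-dimethyl-2-[(5E)-3-methyl-7-oxoocta-3,5-dien-1-yl]cyclohex-2-ene-1-carboxylate | C[C@]1(C(=O)OC)CCCC(C)=C1CCC(C)=C/C=C/C(C)=O
F3 | step 9 | methyl (4S,5R,10S,11E)-13-oxo-14,15-dinorlabda-8,11-dien-19-oate | CC(=O)/C=C/C1=C(C)CC[C@H]2[C@@](C)(C(=O)OC)CCC[C@]12C
F4 | step 9 | methyl (4S,5R,10S)-13-oxo-14,15-dinorlabd-8-en-19-oate | CC(=O)CCC1=C(C)CC[C@H]2[C@@](C)(C(=O)OC)CCC[C@]12C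
F5 | step 3 | [(2S)-2-(methoxymethyl)pyrrolidin-1-yl]{3-methyl-2-[2-(2-methyl-1,3-dioxolan-2-yl)ethyl]cyclohexa-2,5-dien-1-yl}methanone | COC[C@@H]1CCCN1C(=O)C1C=CCC(C)=C1CCC1(C)OCCO1
F6 | step 11 | (4S,5R,10S)-15,16-dinorlabd-8-en-13-yn-19-oic acid | C#CCCC1=C(C)CC[C@H]2[C@@](C)(C(=O)O)CCC[C@]12C
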